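**Plan**

- Retrosynthesis: the two carbinols and the phenol are traced back to a methyl ester and two pivalates. The C3–C3a bond is then cut by reversing a 1,2-shift of ring A, which puts the ester carbon back between C3 and C3a and expands the dihydrofuran to the pyranone of a (2S)-flavanone.
- Enabling feature: C3 of the target carries ring A (through C3a) and a one-carbon oxygenated arm on the same atom, next to the O1–C2(aryl) unit. This is the pattern left when C4 of a flavanone is pushed out of the ring.
- Further cuts: the flavanone at C2–aryl (syringyl boronic acid plus chromone), the chromone at C6–CH2 (alkylborane plus aryl bromide) and at O1–C2/C2–C3 (one-carbon annulation of an o-hydroxyacetophenone).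
- Forward order: ring A is bought, the pyranone is closed (step 2), the chain (step 3) and the syringyl ring (step 6) are attached, the pyranone is contracted to the dihydrofuran (step 7), and hydride frees the three hydroxyl groups (step 8).
- Stereochemistry: C2 (S) comes from ligand-controlled Pd-catalysed aryl addition to the chromone. C3 is set trans to the C2 aryl group during the contraction, so the (2S,3S)-ester and the (2S,3R)-target have the same arrangement in space.

Key step: step 7

Assumption: the Pd/t-BuPyOX catalyst is taken to attack the chromone on the same face as it attacks 3-substituted cyclohexenones, so the (R)-ligand is specified for the (2S)-flavanone; if the sense proves opposite, the (S)-ligand is used and nothing else changes.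

**Step 1**
Reactants: 1 1-(2-hydroxy-3-methoxyphenyl)ethanone
Product: 2 1-(5-bromo-2-hydroxy-3-methoxyphenyl)ethanone
Conditions: NBS (1.05 equiv), MeCN, 0 °C→rt
Reagents that add atoms: N-bromosuccinimide, O=C1CCC(=O)N1Br
Why: Electrophilic aromatic bromination should go to C5, the only free position para to the phenol (both ortho positions are occupied) and meta to the acetyl group, as in the bromination of o-vanillin.

**Step 2**
Reactants: 2 1-(5-bromo-2-hydroxy-3-methoxyphenyl)ethanone
Product: 4 6-bromo-8-methoxy-4H-chromen-4-one, via enaminone 3 (not isolated)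
Conditions: Me2NCH(OMe)2, toluene, 100 °C; then conc. HCl, CH2Cl2, 40 °C
Reagents that add atoms: N,N-dimethylformamide dimethyl acetal, COC(OC)N(C)C
Why: Enaminone condensation of the methyl ketone, followed by acid-promoted intramolecular oxa-Michael addition and loss of dimethylamine, is the standard chromone annulation of o-hydroxyacetophenones, with the acetal supplying C2.

**Step 3**
Reactants: 5 allyl pivalate (prop-2-en-1-yl 2,2-dimethylpropanoate); 4 6-bromo-8-methoxy-4H-chromen-4-one
Product: 7 3-(8-methoxy-4-oxo-4H-chromen-6-yl)propyl pivalate, via alkyl-9-BBN borane 6 (not isolated)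
Conditions: 5 (slight excess over borane), 9-BBN-H, THF, 0 °C→rt; then 4, PdCl2(dppf) (cat.), aq. K3PO4, DMF, 50 °C; dil. HCl work-up
Reagents that add atoms: none
Why: Anti-Markovnikov hydroboration of the terminal alkene and B-alkyl Suzuki–Miyaura coupling of the primary alkylborane with the aryl bromide should join C6 to the propyl chain, the pivalate being inert to borane and phosphate and the acidic work-up re-closing any pyranone opened by base.

**Step 4**
Reactants: 8 4-bromo-2,6-dimethoxyphenol
Product: 9 4-bromo-2,6-dimethoxyphenyl pivalate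
Conditions: PivCl, Et3N, DMAP (cat.), CH2Cl2, 0 °C→rt
Reagents that add atoms: pivaloyl chloride, CC(C)(C)C(Cl)=O
Why: DMAP-catalysed O-acylation of the hindered phenol should give the aryl pivalate, which lowers the electron density of the syringyl ring for the later oxidation and is removed by hydride at the end.

**Step 5**
Reactants: 9 4-bromo-2,6-dimethoxyphenyl pivalate
Product: 10 (3,5-dimethoxy-4-pivaloyloxyphenyl)boronic acid
Conditions: B2(OH)4, XPhos-Pd-G2 (cat.), XPhos, KOAc, EtOH, 80 °C
Reagents that add atoms: tetrahydroxydiboron, OB(O)B(O)O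
Why: Miyaura borylation of the unhindered aryl bromide with tetrahydroxydiboron should give the free boronic acid directly, the weak acetate base leaving the hindered aryl ester intact.

**Step 6**
Reactants: 7 3-(8-methoxy-4-oxo-4H-chromen-6-yl)propyl pivalate; 10 (3,5-dimethoxy-4-pivaloyloxyphenyl)boronic acid
Product: 11 (2S)-2-(3,5-dimethoxy-4-pivaloyloxyphenyl)-8-methoxy-6-(3-pivaloyloxypropyl)chroman-4-one
Conditions: Pd(OCOCF3)2 (5 mol %), (R)-t-BuPyOX (6 mol %), NH4PF6 (30 mol %), H2O (5 equiv), ClCH2CH2Cl, 60 °C
Reagents that add atoms: none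
Why: Pd(II)-catalysed asymmetric conjugate addition of an arylboronic acid to a chromone should form the C2–aryl bond, the tert-butyl group of the pyridine-oxazoline ligand shielding one face in the enantio-determining insertion of C2=C3 into the aryl–Pd bond so that C2 is set as S, after which water protonates the Pd enolate.

**Step 7**
Reactants: 11 (2S)-2-(3,5-dimethoxy-4-pivaloyloxyphenyl)-8-methoxy-6-(3-pivaloyloxypropyl)chroman-4-one
Product: 13 methyl (2S,3S)-trans-2-(3,5-dimethoxy-4-pivaloyloxyphenyl)-7-methoxy-5-(3-pivaloyloxypropyl)-2,3-dihydrobenzofuran-3-carboxylate, via enol ether 12 (not isolated)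
Conditions: PhI(OAc)2 (1.3 equiv), conc. H2SO4, HC(OMe)3, 0 °C→rt; aq. NaHCO3 work-up
Reagents that add atoms: trimethyl orthoformate, COC(OC)OC
Why: Acid and orthoformate should convert the ketone into the 4-methoxy-2H-chromene 12, which iodine(III) attacks at C3; methanol caps the oxocarbenium ion as a ketal, and loss of iodobenzene is then assisted by the ring-A ipso carbon C4a, which moves from C4 to C3 in a phenonium-type 1,2-shift while the dimethoxycarbenium ion left at the old C4 ends as the methyl ester. The closest known reaction is the iodine(III)- or thallium(III)-mediated oxidative ring contraction of flavanones in trimethyl orthoformate to methyl trans-2-aryl-2,3-dihydrobenzofuran-3-carboxylates, a cyclic case of the 1,2-aryl shift that turns aryl alkyl ketones into 2-arylalkanoates. The five-membered ring O1–C2–C3–C3a–C7a is not closed by a cyclisation but arises by ring contraction, the new C3–C3a bond forming as C4 leaves the ring, so C2 is not touched. The new C3 centre is controlled by C2: the iodane should add anti to the C2 aryl group and lie pseudo-equatorial, antiperiplanar to the C4–C4a bond, and migration with inversion at C3 then gives the 2,3-trans ester, which is also the more stable epimer. The step needs ring-A migration to win over the shift of the C2 aryl group (isoflavone) and over dehydrogenation (flavone); this is secured because C4a is ortho to the O1-bearing carbon and correctly aligned, whereas the syringyl ring is made a poorer migrating and less oxidisable group by its pivalate.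

**Step 8**
Reactants: 13 methyl (2S,3S)-trans-2-(3,5-dimethoxy-4-pivaloyloxyphenyl)-7-methoxy-5-(3-pivaloyloxypropyl)-2,3-dihydrobenzofuran-3-carboxylate
Product: 14 4-[(2S,3R)-3-(hydroxymethyl)-5-(3-hydroxypropyl)-7-methoxy-2,3-dihydrobenzofuran-2-yl]-2,6-dimethoxyphenol (CNP0188630.1)
Conditions: LiAlH4 (excess), THF, 0 °C→rt; Rochelle salt work-up
Reagents that add atoms: none
Why: Hydride reduction of the methyl ester to the primary alcohol with reductive cleavage of the alkyl and aryl pivalates should give the target in one operation, neither stereocentre being involved and the trans ester being the stable epimer.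

**Compound list**

1 | 1-(2-hydroxy-3-methoxyphenyl)ethanone | CC(=O)c1cccc(OC)c1O | starting material
2 | 1-(5-bromo-2-hydroxy-3-methoxyphenyl)ethanone | CC(=O)c1cc(Br)cc(OC)c1O | intermediate
3 | (E)-1-(5-bromo-2-hydroxy-3-methoxyphenyl)-3-(dimethylamino)prop-2-en-1-one | CN(C)/C=C/C(=O)c1cc(Br)cc(OC)c1O | intermediate
4 | 6-bromo-8-methoxy-4H-chromen-4-one | O=c1ccoc2c(OC)cc(Br)cc12 | intermediate
5 | allyl pivalate | C=CCOC(=O)C(C)(C)C | starting material
6 | 3-(9-borabicyclo[3.3.1]nonan-9-yl)propyl pivalate | CC(C)(C)C(=O)OCCCB1C2CCCC1CCC2 | intermediate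
7 | 3-(8-methoxy-4-oxo-4H-chromen-6-yl)propyl pivalate | O=c1ccoc2c(OC)cc(CCCOC(=O)C(C)(C)C)cc12 | intermediate
8 | 4-bromo-2,6-dimethoxyphenol | COc1cc(Br)cc(OC)c1O | starting material
9 | 4-bromo-2,6-dimethoxyphenyl pivalate | COc1cc(Br)cc(OC)c1OC(=O)C(C)(C)C | intermediate
10 | (3,5-dimethoxy-4-pivaloyloxyphenyl)boronic acid | COc1cc(B(O)O)cc(OC)c1OC(=O)C(C)(C)C | intermediate
11 | (2S)-2-(3,5-dimethoxy-4-pivaloyloxyphenyl)-8-methoxy-6-(3-pivaloyloxypropyl)chroman-4-one | COc1cc([C@H]2Oc3c(OC)cc(CCCOC(=O)C(C)(C)C)cc3C(=O)C2)cc(OC)c1OC(=O)C(C)(C)C | intermediate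
12 | (2S)-2-(3,5-dimethoxy-4-pivaloyloxyphenyl)-4,8-dimethoxy-6-(3-pivaloyloxypropyl)-2H-chromene | COc1cc([C@H]2Oc3c(OC)cc(CCCOC(=O)C(C)(C)C)cc3C(OC)=C2)cc(OC)c1OC(=O)C(C)(C)C | intermediate
13 | methyl (2S,3S)-trans-2-(3,5-dimethoxy-4-pivaloyloxyphenyl)-7-methoxy-5-(3-pivaloyloxypropyl)-2,3-dihydrobenzofuran-3-carboxylate | COc1cc([C@H]2Oc3c(OC)cc(CCCOC(=O)C(C)(C)C)cc3[C@@H]2C(=O)OC)cc(OC)c1OC(=O)C(C)(C)C | intermediate
14 | 4-[(2S,3R)-3-(hydroxymethyl)-5-(3-hydroxypropyl)-7-methoxy-2,3-dihydrobenzofuran-2-yl]-2,6-dimethoxyphenol (trans) | COc1cc([C@H]2Oc3c(OC)cc(CCCO)cc3[C@@H]2CO)cc(OC)c1O | target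

**Count**

Total steps: 8. Longest linear sequence: 6 steps (steps 1, 2, 3, 6, 7, 8); steps 4 and 5 make the boronic acid for the convergent step 6.

**Steps most likely to fail**

Step 7. After iodination at C3 the intermediate may lose a proton instead of rearranging (dehydrogenation to the flavone), or the C2 aryl group may shift in place of ring A. The electron-rich rings may also be attacked by iodine(III), and the strong acid may open the pyranone reversibly and erode the configuration at C2. The fallback sets out from 11 and returns at 13; it separates activation from migration and brings no oxidant near the arenes at the rearrangement stage. Bromination of 11 with phenyltrimethylammonium tribromide in THF at 0 °C→rt should give the trans-3-bromoflavanone F1. Trimethyl orthoformate and catalytic TsOH in methanol should convert it into the bromo dimethyl ketal F2, whose equatorial C3–Br bond is antiperiplanar to C4–C4a. AgBF4 in methanol (ZnBr2 in toluene as the alternative Lewis acid) should then ionise the bromide with the same 1,2-shift of ring A, as in the rearrangement of α-halo aryl ketals to 2-arylalkanoates, and aqueous work-up should deliver 13 with the trans arrangement set by inversion at C3.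

Step 6. The aryl transfer may show poor facial selectivity on this 8-methoxychromone, or protodeboronation of 10 may outrun carbopalladation. The fallback sets out from 7 and 10 and returns at 11; it gives up asymmetric induction in favour of resolution. The same addition run with 2,2'-bipyridine as an achiral ligand should give the racemic flavanone F3. Asymmetric transfer hydrogenation with Cp*RhCl[(R,R)-TsDPEN] and HCO2H/Et3N in EtOAc at rt, stopped near half conversion, is expected to reduce the (2R)-enantiomer to the (2R,4R)-cis-flavan-4-ol F4. The untouched (2S)-ketone 11 is then separated by chromatography.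

Step 3. The aqueous base needed for boron-to-palladium transfer may open the γ-pyrone, and the alkylpalladium intermediate may undergo β-hydride elimination or the bromide may be reduced. The fallback sets out from 2 and returns at 7; it attaches the chain before the pyranone exists. Borane 6 is coupled with the bromo ketone 2 (Pd(OAc)2/SPhos, K3PO4, THF/H2O, 60 °C) to give 3-(3-acetyl-4-hydroxy-5-methoxyphenyl)propyl pivalate F5. Treatment with Me2NCH(OMe)2 as in step 2 should give the enaminone F6, which conc. HCl in CH2Cl2 closes to chromone 7.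

**Further compounds**

F1 | step 7 | 3-[(2R,3R)-3-bromo-2-(3,5-dimethoxy-4-pivaloyloxyphenyl)-8-methoxy-4-oxochroman-6-yl]propyl pivalate (trans; C2 as in 11, descriptor changed by priority only) | COc1cc([C@H]2Oc3c(OC)cc(CCCOC(=O)C(C)(C)C)cc3C(=O)[C@@H]2Br)cc(OC)c1OC(=O)C(C)(C)C
F2 | step 7 | 3-[(2R,3R)-3-bromo-2-(3,5-dimethoxy-4-pivaloyloxyphenyl)-4,4,8-trimethoxychroman-6-yl]propyl pivalate (trans) | COc1cc([C@H]2Oc3c(OC)cc(CCCOC(=O)C(C)(C)C)cc3C(OC)(OC)[C@@H]2Br)cc(OC)c1OC(=O)C(C)(C)C
F3 | step 6 | rac-2-(3,5-dimethoxy-4-pivaloyloxyphenyl)-8-methoxy-6-(3-pivaloyloxypropyl)chroman-4-one | COc1cc(C2Oc3c(OC)cc(CCCOC(=O)C(C)(C)C)cc3C(=O)C2)cc(OC)c1OC(=O)C(C)(C)C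
F4 | step 6 | 3-[(2R,4R)-2-(3,5-dimethoxy-4-pivaloyloxyphenyl)-4-hydroxy-8-methoxychroman-6-yl]propyl pivalate (cis) | COc1cc([C@@H]2Oc3c(OC)cc(CCCOC(=O)C(C)(C)C)cc3[C@H](O)C2)cc(OC)c1OC(=O)C(C)(C)C
F5 | step 3 | 3-(3-acetyl-4-hydroxy-5-methoxyphenyl)propyl pivalate | CC(=O)c1cc(CCCOC(=O)C(C)(C)C)cc(OC)c1O
F6 | step 3 | (E)-3-[3-(3-dimethylaminoprop-2-enoyl)-4-hydroxy-5-methoxyphenyl]propyl pivalate | CN(C)/C=C/C(=O)c1cc(CCCOC(=O)C(C)(C)C)cc(OC)c1O
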